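**Retrosynthetic overview**
1. The target is read as (2S,4R)-7,3',4'-trihydroxyflavan-(4β→8)-(+)-catechin: upper unit 2,4-trans, lower unit 2R,3S, linked at C8. The last step is hydrogenolysis of six O-benzyl groups.
2. Key disconnection: the C4(upper)–C8(lower) interflavan bond and the C4 stereocentre, made by a new chiral-phosphoric-acid-catalysed 1,6-arylation of a flavan para-quinone methide (from a 7-hydroxyflavan-4-ol) with tetra-O-benzyl-(+)-catechin.
3. Upper unit: a (2S,4S)-flavan-4-ol from asymmetric transfer hydrogenation with kinetic resolution of a racemic flavanone (fixes C2). The flavanone comes from oxa-Michael closure of a 2'-hydroxychalcone made by Claisen–Schmidt condensation.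
4. Lower unit: (+)-catechin from the chiral pool (2R,3S centres in place), benzylated on its four phenols.
5. Ring order: rings A and B of the upper unit come from the two aromatic starting materials and its ring C is closed in step 3. The lower unit's rings are preformed, and the halves are joined in step 7.

The enantiomer of the phosphoric acid in step 7 is the one that reinforces the substrate's preference for the 2,4-trans configuration drawn.

**Route**

Step 1
Reactants: 1 2,4-dihydroxyacetophenone
Product: 2 4-allyloxy-2-hydroxyacetophenone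
Conditions: allyl bromide (1.05 equiv), K2CO3 (1.1 equiv), acetone, reflux, 6 h
Reagents that add atoms: allyl bromide, C=CCBr
Why: Williamson etherification is selective for the 4-OH because the 2-OH is tied up in a hydrogen bond to the ketone and is less acidic and less nucleophilic.

Step 2
Reactants: 2 4-allyloxy-2-hydroxyacetophenone; 3 3,4-bis(benzyloxy)benzaldehyde
Product: 4 (E)-1-[4-(allyloxy)-2-hydroxyphenyl]-3-[3,4-bis(benzyloxy)phenyl]prop-2-en-1-one
Conditions: KOH (50% aq., 5 equiv), EtOH, rt, 36 h; then 1 M HCl to pH 3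
Reagents that add atoms: none
Why: Claisen–Schmidt condensation (aldol addition then dehydration) gives the conjugated E-chalcone, and allyl and benzyl ethers are inert to hydroxide.

Step 3
Reactants: 4 (E)-1-[4-(allyloxy)-2-hydroxyphenyl]-3-[3,4-bis(benzyloxy)phenyl]prop-2-en-1-one
Product: 5 rac-7-(allyloxy)-2-[3,4-bis(benzyloxy)phenyl]chroman-4-one
Conditions: NaOAc (3 equiv), EtOH/H2O 10:1, reflux, 36 h; unreacted 4 recycled
Reagents that add atoms: none
Why: Base-mediated intramolecular oxa-Michael addition of the 2'-phenol closes ring C (chalcone–flavanone isomerisation) to give the racemic flavanone, the equilibrium being driven by recycling recovered chalcone.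

Step 4
Reactants: 5 rac-7-(allyloxy)-2-[3,4-bis(benzyloxy)phenyl]chroman-4-one
Product: 6 (2S,4S)-7-(allyloxy)-2-[3,4-bis(benzyloxy)phenyl]chroman-4-ol
Conditions: RuCl[(S,S)-TsDPEN](p-cymene) (1 mol%), HCO2H/Et3N 5:2, EtOAc, 30 °C, stopped at about 48% conversion; chromatography, recrystallisation
Reagents that add atoms: none
Why: Noyori–Ikariya asymmetric transfer hydrogenation run as a kinetic resolution: the (S,S)-catalyst makes the (4S)-carbinol (same sense as chroman-4-one to (S)-chroman-4-ol), and only in (2S)-5 is that face also the favoured axial one anti to the 2-aryl group, so (2S)-5 is reduced fast to cis-(2S,4S)-6 and C2 is fixed by resolution, while the (2R)-enantiomer of 5 is recovered, re-racemised under the conditions of step 3 and recycled.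

Step 5
Reactants: 6 (2S,4S)-7-(allyloxy)-2-[3,4-bis(benzyloxy)phenyl]chroman-4-ol
Product: 7 (2S,4S)-2-[3,4-bis(benzyloxy)phenyl]chromane-4,7-diol
Conditions: Pd(PPh3)4 (3 mol%), morpholine (5 equiv), THF, rt, 1 h; pH 7 buffer work-up, Et3N-deactivated silica
Reagents that add atoms: none
Why: Tsuji–Trost-type deallylation, in which zerovalent palladium ionises the aryl allyl ether and morpholine takes up the allyl group, frees the 7-OH under non-acidic conditions that leave the benzyl ethers, the acid-labile 4-OH and both stereocentres untouched.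

Step 6
Reactants: 8 (+)-catechin
Product: 9 (2R,3S)-5,7-bis(benzyloxy)-2-[3,4-bis(benzyloxy)phenyl]chroman-3-ol
Conditions: BnBr (4.4 equiv), K2CO3 (5 equiv), DMF, 0 °C to rt, N2, 16 h
Reagents that add atoms: benzyl bromide, BrCc1ccccc1
Why: Williamson O-benzylation with carbonate alkylates only the four phenols (the aliphatic 3-OH is not deprotonated), and the mild oxygen-free conditions leave C2 and C3 unchanged.

Step 7
Reactants: 7 (2S,4S)-2-[3,4-bis(benzyloxy)phenyl]chromane-4,7-diol; 9 (2R,3S)-5,7-bis(benzyloxy)-2-[3,4-bis(benzyloxy)phenyl]chroman-3-ol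
Product: 11 (2R,3S)-5,7-bis(benzyloxy)-2-[3,4-bis(benzyloxy)phenyl]-8-{(2S,4R)-2-[3,4-bis(benzyloxy)phenyl]-7-hydroxychroman-4-yl}chroman-3-ol, via para-quinone methide 10 (not isolated)
Conditions: TRIP [3,3'-bis(2,4,6-triisopropylphenyl)-1,1'-binaphthyl-2,2'-diyl hydrogen phosphate] (10 mol%, the matched enantiomer being chosen by trial), 9 (2.5 equiv, excess recovered), 4 Å MS, toluene/CH2Cl2 4:1, −20 to 0 °C, 7 added over 4 h
Reagents that add atoms: none
Why: Proposed new method: the phosphoric acid dehydrates the para-hydroxybenzylic alcohol 7 to para-quinone methide 10 (the C4 configuration of 7 is erased, so any 4-epimer converges), then the phosphate bridges the C7 carbonyl of 10 (P–OH···O=C) and the 3-OH of 9 (P=O···H–O) and so delivers the innately most nucleophilic C8 of the tribenzyloxy ring A of 9 to C4 in a 1,6-conjugate Friedel–Crafts addition along the torsionally favoured pseudo-axial trajectory anti to the pseudo-equatorial 2-aryl group, which rearomatises ring A of the upper unit and sets the 4R (4β, 2,4-trans) centre under combined substrate and catalyst control; the closest known reaction type is the chiral-phosphoric-acid-catalysed enantioselective 1,6-addition of electron-rich arenes (indoles, naphthols, phenols) to para-quinone methides generated in situ from para-hydroxybenzyl alcohols, which has not been shown for a cyclic flavan-derived quinone methide, for a flavan-3-ol nucleophile or for interflavan bond formation.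

Step 8
Reactants: 11 (2R,3S)-5,7-bis(benzyloxy)-2-[3,4-bis(benzyloxy)phenyl]-8-{(2S,4R)-2-[3,4-bis(benzyloxy)phenyl]-7-hydroxychroman-4-yl}chroman-3-ol
Product: 12 (2R,3S)-2-(3,4-dihydroxyphenyl)-8-[(2S,4R)-2-(3,4-dihydroxyphenyl)-7-hydroxychroman-4-yl]chromane-3,5,7-triol
Conditions: H2 (1 atm), Pd(OH)2/C (20 wt%), THF/MeOH/H2O 20:1:1, rt, 12 h; filtration, Sephadex LH-20
Reagents that add atoms: none
Why: Catalytic hydrogenolysis cleaves the six aryl benzyl ethers, while the cyclic C2–O1 ethers and the diarylmethine C4–C8 bond are far slower to cleave under these neutral conditions, so no stereocentre is touched.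

**Compound list**
1 | 2,4-dihydroxyacetophenone | CC(=O)c1ccc(O)cc1O | starting material
2 | 4-allyloxy-2-hydroxyacetophenone | CC(=O)c1ccc(OCC=C)cc1O | intermediate
3 | 3,4-bis(benzyloxy)benzaldehyde | O=Cc1ccc(OCc2ccccc2)c(OCc2ccccc2)c1 | starting material
4 | (E)-1-[4-(allyloxy)-2-hydroxyphenyl]-3-[3,4-bis(benzyloxy)phenyl]prop-2-en-1-one (2'-hydroxychalcone) | O=C(/C=C/c1ccc(OCc2ccccc2)c(OCc2ccccc2)c1)c1ccc(OCC=C)cc1O | intermediate
5 | rac-7-(allyloxy)-2-[3,4-bis(benzyloxy)phenyl]chroman-4-one (racemic flavanone) | O=C1CC(c2ccc(OCc3ccccc3)c(OCc3ccccc3)c2)Oc2cc(OCC=C)ccc21 | intermediate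
6 | (2S,4S)-7-(allyloxy)-2-[3,4-bis(benzyloxy)phenyl]chroman-4-ol (2,4-cis) | C=CCOc1ccc2c(c1)O[C@H](c1ccc(OCc3ccccc3)c(OCc3ccccc3)c1)C[C@@H]2O | intermediate
7 | (2S,4S)-2-[3,4-bis(benzyloxy)phenyl]chromane-4,7-diol | Oc1ccc2c(c1)O[C@H](c1ccc(OCc3ccccc3)c(OCc3ccccc3)c1)C[C@@H]2O | intermediate
8 | (+)-catechin, (2R,3S)-2-(3,4-dihydroxyphenyl)chromane-3,5,7-triol | Oc1cc(O)c2c(c1)O[C@H](c1ccc(O)c(O)c1)[C@@H](O)C2 | starting material
9 | 5,7,3',4'-tetra-O-benzyl-(+)-catechin, (2R,3S)-5,7-bis(benzyloxy)-2-[3,4-bis(benzyloxy)phenyl]chroman-3-ol | c1ccccc1COc1cc(OCc3ccccc3)c2c(c1)O[C@H](c1ccc(OCc3ccccc3)c(OCc3ccccc3)c1)[C@@H](O)C2 | intermediate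
10 | (2S)-2-[3,4-bis(benzyloxy)phenyl]-2,3-dihydro-7H-chromen-7-one (para-quinone methide, C4=C4a) | O=C1C=CC2=CC[C@@H](c3ccc(OCc4ccccc4)c(OCc4ccccc4)c3)OC2=C1 | intermediate (not isolated)
11 | (2R,3S)-5,7-bis(benzyloxy)-2-[3,4-bis(benzyloxy)phenyl]-8-{(2S,4R)-2-[3,4-bis(benzyloxy)phenyl]-7-hydroxychroman-4-yl}chroman-3-ol | Oc1ccc2c(c1)O[C@H](c1ccc(OCc3ccccc3)c(OCc3ccccc3)c1)C[C@H]2c1c(OCc3ccccc3)cc(OCc3ccccc3)c2c1O[C@H](c1ccc(OCc3ccccc3)c(OCc3ccccc3)c1)[C@@H](O)C2 | intermediate
12 | (2R,3S)-2-(3,4-dihydroxyphenyl)-8-[(2S,4R)-2-(3,4-dihydroxyphenyl)-7-hydroxychroman-4-yl]chromane-3,5,7-triol | Oc1ccc2c(c1)O[C@H](c1ccc(O)c(O)c1)C[C@H]2c1c(O)cc(O)c2c1O[C@H](c1ccc(O)c(O)c1)[C@@H](O)C2 | target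

**Step count and risks**

Total steps: 8. Longest linear sequence: 7 steps (steps 1, 2, 3, 4, 5, 7, 8 from compound 1); the catechin branch is 3 steps (6, 7, 8).

Three steps most likely to fail:

Step 7 (the proposed new method). Risks are too little acidity for turnover, self-condensation of 7 through its own phenolic ring, or weak catalyst reinforcement of the 2,4-trans preference. The fallback uses known chemistry, sets out from 6 (with 9) and returns to the route at 11. The still 7-O-allylated alcohol 6 and 9 (2.5 equiv) are condensed with BF3·OEt2 (20 mol%) in CH2Cl2 at −40 to 0 °C. This is the classical Lewis-acid dehydrative Friedel–Crafts coupling of a flavan-4-ol with a phloroglucinol-type flavan. Ionisation at C4 and substrate-controlled axial attack anti to the 2-aryl group give mainly the 2,4-trans dimer (2R,3S)-8-{(2S,4R)-7-(allyloxy)-2-[3,4-bis(benzyloxy)phenyl]chroman-4-yl}-5,7-bis(benzyloxy)-2-[3,4-bis(benzyloxy)phenyl]chroman-3-ol F1. The 2,4-cis epimer is removed by chromatography, and deallylation with Pd(PPh3)4/morpholine in THF as in step 5 gives 11.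

Step 4 (kinetic resolution). Risks are a modest selectivity factor for this substitution pattern or base-induced ring opening of the flavanone. The fallback sets out from 5 and returns at 6, replacing metal-catalysed resolution of the ketone by enzymatic resolution of the alcohol. NaBH4 in MeOH/THF at 0 °C reduces racemic 5 by axial hydride delivery to racemic cis-7-(allyloxy)-2-[3,4-bis(benzyloxy)phenyl]chroman-4-ol F2. Lipase PS (Burkholderia cepacia lipase) with vinyl acetate in tert-butyl methyl ether at 35 °C then acylates the (4R)-enantiomer, as predicted by Kazlauskas' rule, to (2R,4R)-4-acetoxy-7-(allyloxy)-2-[3,4-bis(benzyloxy)phenyl]chromane F3. The unreacted (2S,4S)-alcohol 6 is separated by chromatography at about 52% conversion.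

Step 8 (global debenzylation). Risks are stalling at partially benzylated stages, hydrogenolysis at the doubly benzylic C4 or at C2–O1, and air oxidation of the polyphenol. The fallback sets out from 11 and returns at 12, replacing hydrogenolysis by Lewis-acid dealkylation: BCl3 (excess) with pentamethylbenzene as benzyl-cation scavenger in CH2Cl2 at −78 °C, then MeOH quench and Sephadex LH-20. The low temperature protects the acid-sensitive interflavan bond, and the fallback passes through no new compound (F0).

Further compounds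
F1 | step 7 | (2R,3S)-8-{(2S,4R)-7-(allyloxy)-2-[3,4-bis(benzyloxy)phenyl]chroman-4-yl}-5,7-bis(benzyloxy)-2-[3,4-bis(benzyloxy)phenyl]chroman-3-ol | C=CCOc1ccc2c(c1)O[C@H](c1ccc(OCc3ccccc3)c(OCc3ccccc3)c1)C[C@H]2c1c(OCc3ccccc3)cc(OCc3ccccc3)c2c1O[C@H](c1ccc(OCc3ccccc3)c(OCc3ccccc3)c1)[C@@H](O)C2
F2 | step 4 | racemic cis-7-(allyloxy)-2-[3,4-bis(benzyloxy)phenyl]chroman-4-ol (1:1 mixture of the (2S,4S)- and (2R,4R)-enantiomers) | C=CCOc1ccc2c(c1)O[C@H](c1ccc(OCc3ccccc3)c(OCc3ccccc3)c1)C[C@@H]2O.C=CCOc1ccc2c(c1)O[C@@H](c1ccc(OCc3ccccc3)c(OCc3ccccc3)c1)C[C@H]2O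
F3 | step 4 | (2R,4R)-4-acetoxy-7-(allyloxy)-2-[3,4-bis(benzyloxy)phenyl]chromane | C=CCOc1ccc2c(c1)O[C@@H](c1ccc(OCc3ccccc3)c(OCc3ccccc3)c1)C[C@H]2OC(C)=O
F0 | step 8 | none | none
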